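Everything rests on disconnecting the C4–C5 bond of the bicyclic end group (carotenoid numbering: carbocycle C1–C6, ether ring O1–C8–C7–C6–C5, chain C9–C8′). That ether ring, with its quaternary C5, is read as a dearomatised 5-methyl-2-oxyfuran: in one operation a Lewis acid lets the γ-carbon C5 of a 2-silyloxyfuran open a tethered, resolved (R)-oxirane at its primary carbon C4, which closes the cyclohexane, sets C5 cis to the C3 oxygen, converts the furan into the butenolide and frees the C3 hydroxyl. The precursor is a 5-methyl-2-(triisopropylsilyloxy)furan whose C6 carries a CMe2–CH2–oxirane chain; the polyene is attached afterwards at the lactone carbon C8.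

Key step: step 8

Assumption: ethyl (2E)-4-(diethoxyphosphoryl)-2-methylbut-2-enoate (compound 29) is taken as a purchasable, (E)-configured reagent.

Step 1
Reactants: 1 2,2-dimethylpent-4-enoic acid; 2 ethyllithium
Product: 4 4,4-dimethylhept-6-en-3-one, via dilithium gem-diolate 3 (not isolated)
Conditions: EtLi (2.2 equiv), Et2O, 0 → 20 °C; inverse quench into cold 1 M HCl
Reagents that add atoms: none
Why: Ketone synthesis from a carboxylic acid and an organolithium: the second equivalent adds to the lithium carboxylate to give a gem-diolate that releases the ketone only on acidic work-up, and the quaternary α-carbon further suppresses over-addition.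

Step 2
Reactants: 4 4,4-dimethylhept-6-en-3-one
Product: 6 (±)-2-hydroxy-4,4-dimethylhept-6-en-3-one, via potassium enolate 5 (not isolated)
Conditions: KN(SiMe3)2, THF, −78 °C; then 3-phenyl-2-(phenylsulfonyl)oxaziridine, −78 °C; aq. NH4Cl
Reagents that add atoms: 3-phenyl-2-(phenylsulfonyl)oxaziridine, O=S(=O)(c1ccccc1)N1OC1c1ccccc1
Why: Enolate hydroxylation with an N-sulfonyloxaziridine: the ketone can enolise only towards the ethyl group, the terminal alkene is inert, and the new carbinol centre is racemic, which is harmless because it becomes sp2 in step 7.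

Step 3
Reactants: 6 (±)-2-hydroxy-4,4-dimethylhept-6-en-3-one; 7 diethylphosphonoacetic acid
Product: 8 (±)-4,4-dimethyl-3-oxohept-6-en-2-yl (diethoxyphosphoryl)acetate
Conditions: DCC, DMAP (cat.), CH2Cl2, 0 → 20 °C
Reagents that add atoms: none
Why: Steglich esterification of an unhindered secondary alcohol with a carbodiimide-activated acid should proceed cleanly under neutral conditions.

Step 4
Reactants: 8 (±)-4,4-dimethyl-3-oxohept-6-en-2-yl (diethoxyphosphoryl)acetate
Product: 10 (±)-5-methyl-4-(2-methylpent-4-en-2-yl)furan-2(5H)-one, via sodium phosphonate carbanion 9 (not isolated)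
Conditions: NaH, THF, 0 → 65 °C
Reagents that add atoms: none
Why: Intramolecular Horner–Wadsworth–Emmons olefination: the phosphonate carbanion reaches the neighbouring ketone through a five-membered ring, which should overcome the hindrance of the tert-alkyl ketone and give the butenolide directly.

Step 5
Reactants: 10 (±)-5-methyl-4-(2-methylpent-4-en-2-yl)furan-2(5H)-one
Product: 11 5-methyl-4-[2-methyl-1-(oxiran-2-yl)propan-2-yl]furan-2(5H)-one (all stereoisomers)
Conditions: mCPBA, NaHCO3, CH2Cl2, 0 → 20 °C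
Reagents that add atoms: 3-chloroperoxybenzoic acid, OOC(=O)c1cccc(Cl)c1
Why: Prilezhaev epoxidation: the peracid attacks the isolated terminal alkene while the electron-poor butenolide double bond is inert, and no stereocontrol is needed at this stage.

Step 6
Reactants: 11 5-methyl-4-[2-methyl-1-(oxiran-2-yl)propan-2-yl]furan-2(5H)-one
Product: 12 5-methyl-4-{2-methyl-1-[(2R)-oxiran-2-yl]propan-2-yl}furan-2(5H)-one (both lactone C-5 epimers)
Conditions: (R,R)-(salen)Co(OAc) (1 mol%; salen = N,N′-bis(3,5-di-tert-butylsalicylidene)cyclohexane-1,2-diamine dianion), H2O (0.55 equiv), THF, 0 → 20 °C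
Reagents that add atoms: none
Why: Hydrolytic kinetic resolution of a terminal epoxide: the (R,R)-configured trivalent cobalt salen acetate should hydrate the (S)-oxirane selectively and leave the (R)-oxirane, which fixes C3 of the target, while the lactone stereocentre stays as an irrelevant mixture.

Step 7
Reactants: 12 5-methyl-4-{2-methyl-1-[(2R)-oxiran-2-yl]propan-2-yl}furan-2(5H)-one
Product: 13 {[5-methyl-4-{2-methyl-1-[(2R)-oxiran-2-yl]propan-2-yl}furan-2-yl]oxy}tri(propan-2-yl)silane
Conditions: Et3N (3 equiv), TIPSOTf (1.1 equiv), CH2Cl2, −78 → 0 °C; pentane, cold aq. NaHCO3, filtration through Et3N-deactivated silica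
Reagents that add atoms: triisopropylsilyl trifluoromethanesulfonate, CC(C)[Si](C(C)C)(C(C)C)OS(=O)(=O)C(F)(F)F
Why: Silylative soft enolisation of a butenolide to the 2-silyloxyfuran erases the lactone stereocentre; the triflate is added to excess amine at low temperature so that the oxirane is not activated, and the bulky triisopropylsilyl group makes the furan robust enough to isolate.

Step 8
Reactants: 13 {[5-methyl-4-{2-methyl-1-[(2R)-oxiran-2-yl]propan-2-yl}furan-2-yl]oxy}tri(propan-2-yl)silane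
Product: 15 (6R,7aR)-6-hydroxy-4,4,7a-trimethyl-5,6,7,7a-tetrahydro-1-benzofuran-2(4H)-one, via difluoroboryl ether 14 (not isolated)
Conditions: BF3·OEt2 (1.2 equiv), CH2Cl2 (0.01 M), −78 → −20 °C; then aq. NaHCO3
Reagents that add atoms: none
Why: Proposed new method: BF3 coordinates the oxirane oxygen, the γ-carbon C5 of the silyloxyfuran attacks the primary carbon C4 from the rear, and the silyloxy-oxocarbenium ion so formed collapses to the butenolide by loss of the silyl group as the fluorosilane, the C3 oxygen being freed on work-up; the closest known reaction types are vinylogous Mukaiyama reactions of 2-silyloxyfurans that create γ-quaternary butenolides and Lewis-acid cyclisations of epoxides terminated by furans or arenes. The cyclohexane C1–C6 closes by a 6-endo opening of the oxirane, a Friedel–Crafts-like attack by the furan carbon next to the tether. The new stereocentre C5 is controlled by the resolved carbon C3: rear-side attack at C4 forces the C3–O bond anti to the forming C4–C5 bond, that is equatorial in a chair transition state, while O1 stays in the furan plane and is equatorial as well, so the 3,5-cis (5R) isomer should form and only a boat would give the trans isomer. Two selectivities are needed: C5 against C7 as the nucleophilic carbon, both of which would close a six-membered ring, secured by the intrinsic γ-preference of 2-silyloxyfurans and by the triisopropylsilyloxy group that shields C7; and C4 against C3 as the electrophilic carbon, secured by the primary terminus and by the strain of the five-membered alternative. High dilution and low temperature are meant to suppress hydride-shift rearrangement of the activated oxirane and intermolecular alkylation.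

Step 9
Reactants: 15 (6R,7aR)-6-hydroxy-4,4,7a-trimethyl-5,6,7,7a-tetrahydro-1-benzofuran-2(4H)-one
Product: 17 (6R,7aR)-4,4,7a-trimethyl-2,4,5,6,7,7a-hexahydro-1-benzofuran-2,6-diyl diacetate (both C-2 epimers), via bis(diisobutylaluminium) lactol alkoxide 16 (not isolated)
Conditions: i-Bu2AlH (2.3 equiv), CH2Cl2, −78 °C; then pyridine, DMAP, Ac2O (6 equiv), −78 → 0 °C; aq. potassium sodium tartrate
Reagents that add atoms: acetic anhydride, CC(=O)OC(C)=O
Why: Reductive acetylation of a lactone: the hydride adds once to the butenolide carbonyl and the aluminium hemiacetal is acetylated in the same flask before it can open, the C3 aluminium alkoxide being acetylated at the same time so that the C3 oxygen is masked without a separate step; C5 is quaternary, so the lactol acetate cannot aromatise.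

Step 10
Reactants: 18 but-2-yn-1-ol
Product: 19 (but-2-yn-1-yloxy)(tert-butyl)dimethylsilane
Conditions: TBSCl, imidazole, CH2Cl2, 20 °C
Reagents that add atoms: tert-butyl(chloro)dimethylsilane, CC(C)(C)[Si](C)(C)Cl
Why: Standard silylation of a primary alcohol protects the future C11 oxygen against the organometallic steps.

Step 11
Reactants: 19 (but-2-yn-1-yloxy)(tert-butyl)dimethylsilane
Product: 21 tert-butyl{[(2E)-3-iodobut-2-en-1-yl]oxy}dimethylsilane, via alkenylzirconocene chloride 20 (not isolated)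
Conditions: Cp2Zr(H)Cl (1.5 equiv), THF, 20 → 40 °C; then I2, 0 °C
Reagents that add atoms: iodine, [I][I]
Why: Hydrozirconation–iodinolysis of an internal alkyne: syn addition of Zr–H, equilibrated by a slight excess of the hydride, should place zirconium on the less hindered methyl-bearing carbon, and iodine replaces it with retention, which fixes the (E) geometry of the later C9=C10 bond.

Step 12
Reactants: 21 tert-butyl{[(2E)-3-iodobut-2-en-1-yl]oxy}dimethylsilane; 17 (6R,7aR)-4,4,7a-trimethyl-2,4,5,6,7,7a-hexahydro-1-benzofuran-2,6-diyl diacetate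
Product: 24 (2R,6R,7aR)-2-[(2E)-4-{[tert-butyl(dimethyl)silyl]oxy}but-2-en-2-yl]-4,4,7a-trimethyl-2,4,5,6,7,7a-hexahydro-1-benzofuran-6-yl acetate, via alkenyllithium 22 (not isolated), via alkenylzinc bromide 23 (not isolated)
Conditions: 21, t-BuLi (2 equiv), Et2O, −78 °C; ZnBr2 (1.5 equiv), THF, −78 → 0 °C; then 17, −40 → 0 °C
Reagents that add atoms: none
Why: Substitution of an unsaturated lactol acetate by an alkenylzinc halide through the allylic oxocarbenium ion (C-glycosylation type): iodine–lithium exchange and transmetallation keep the alkene geometry, and the alkenyl group should enter at C8 (C6 is fully substituted) on the face away from the axial C5 methyl, which the syn-axial C1 methyl pushes over O1, to set 8R; the bias is expected to be modest, and the minor C8 epimer, a diastereomer, is removed by chromatography.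

Step 13
Reactants: 24 (2R,6R,7aR)-2-[(2E)-4-{[tert-butyl(dimethyl)silyl]oxy}but-2-en-2-yl]-4,4,7a-trimethyl-2,4,5,6,7,7a-hexahydro-1-benzofuran-6-yl acetate
Product: 25 (2R,6R,7aR)-2-[(2E)-4-hydroxybut-2-en-2-yl]-4,4,7a-trimethyl-2,4,5,6,7,7a-hexahydro-1-benzofuran-6-yl acetate
Conditions: Bu4NF, AcOH (1:1), THF, 0 → 20 °C
Reagents that add atoms: none
Why: Fluoride cleavage of a primary silyl ether under near-neutral buffered conditions should leave the secondary acetate and the acid-labile bis-allylic C8–O bond untouched.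

Step 14
Reactants: 25 (2R,6R,7aR)-2-[(2E)-4-hydroxybut-2-en-2-yl]-4,4,7a-trimethyl-2,4,5,6,7,7a-hexahydro-1-benzofuran-6-yl acetate
Product: 27 {(2E)-3-[(2R,6R,7aR)-6-(acetyloxy)-4,4,7a-trimethyl-2,4,5,6,7,7a-hexahydro-1-benzofuran-2-yl]but-2-en-1-yl}(triphenyl)phosphonium bromide, via allylic bromide 26 (not isolated)
Conditions: CBr4 (1.1 equiv), PPh3 (1.1 equiv), 2,6-lutidine (0.2 equiv), CH2Cl2, 0 °C; then PPh3 (1.3 equiv), MeCN, 20 °C
Reagents that add atoms: tetrabromomethane, BrC(Br)(Br)Br; triphenylphosphine, c1ccc(cc1)P(c1ccccc1)c1ccccc1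
Why: Appel bromination of the primary allylic alcohol followed by SN2 quaternisation of triphenylphosphine at the primary carbon C11, both under neutral conditions, should disturb neither C8 nor the C9=C10 geometry.

Step 15
Reactants: 28 (2E,4E,6E)-2,7-dimethylocta-2,4,6-trienedial; 29 ethyl (2E)-4-(diethoxyphosphoryl)-2-methylbut-2-enoate
Product: 31 ethyl (2E,4E,6E,8E,10E)-2,6,11-trimethyl-12-oxododeca-2,4,6,8,10-pentaenoate, via sodium phosphonate carbanion 30 (not isolated)
Conditions: 29, NaH, THF, 0 °C; added slowly to 28 (3 equiv), THF, 0 → 20 °C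
Reagents that add atoms: none
Why: Horner–Wadsworth–Emmons olefination with a vinylogous phosphonoacetate: the stabilised carbanion should give the (E)-alkene, and slow addition to an excess of the recoverable dialdehyde favours the mono-adduct over the bis-adduct.

Step 16
Reactants: 27 {(2E)-3-[(2R,6R,7aR)-6-(acetyloxy)-4,4,7a-trimethyl-2,4,5,6,7,7a-hexahydro-1-benzofuran-2-yl]but-2-en-1-yl}(triphenyl)phosphonium bromide; 31 ethyl (2E,4E,6E,8E,10E)-2,6,11-trimethyl-12-oxododeca-2,4,6,8,10-pentaenoate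
Product: 33 ethyl (2E,4E,6E,8E,10E,12E,14E)-15-[(2R,6R,7aR)-6-(acetyloxy)-4,4,7a-trimethyl-2,4,5,6,7,7a-hexahydro-1-benzofuran-2-yl]-2,6,11-trimethylhexadeca-2,4,6,8,10,12,14-heptaenoate, via allylic phosphonium ylide 32 (not isolated)
Conditions: 27, NaN(SiMe3)2 (1.0 equiv), THF, −78 °C; 31, −78 → 20 °C; then heptane, 80 °C
Reagents that add atoms: none
Why: Wittig olefination of a polyenal with a semi-stabilised allylic ylide, the usual C11=C12 connection of carotenoid synthesis: the amide base deprotonates only the phosphonium salt, the ester of 31 is inert, and heating should convert the strained 11Z isomer formed alongside into the all-E polyene.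

Step 17
Reactants: 33 ethyl (2E,4E,6E,8E,10E,12E,14E)-15-[(2R,6R,7aR)-6-(acetyloxy)-4,4,7a-trimethyl-2,4,5,6,7,7a-hexahydro-1-benzofuran-2-yl]-2,6,11-trimethylhexadeca-2,4,6,8,10,12,14-heptaenoate
Product: 34 (2E,4E,6E,8E,10E,12E,14E)-15-[(2R,6R,7aR)-6-hydroxy-4,4,7a-trimethyl-2,4,5,6,7,7a-hexahydro-1-benzofuran-2-yl]-2,6,11-trimethylhexadeca-2,4,6,8,10,12,14-heptaen-1-ol
Conditions: i-Bu2AlH (5 equiv), CH2Cl2, −78 → −20 °C; aq. potassium sodium tartrate
Reagents that add atoms: none
Why: Hydride 1,2-reduction of the conjugated ester to the allylic alcohol should remove the C3 acetate in the same operation, so no separate deprotection is required.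

Step 18
Reactants: 34 (2E,4E,6E,8E,10E,12E,14E)-15-[(2R,6R,7aR)-6-hydroxy-4,4,7a-trimethyl-2,4,5,6,7,7a-hexahydro-1-benzofuran-2-yl]-2,6,11-trimethylhexadeca-2,4,6,8,10,12,14-heptaen-1-ol
Product: 35 (2E,4E,6E,8E,10E,12E,14E)-15-[(2R,6R,7aR)-6-hydroxy-4,4,7a-trimethyl-2,4,5,6,7,7a-hexahydro-1-benzofuran-2-yl]-2,6,11-trimethylhexadeca-2,4,6,8,10,12,14-heptaenal
Conditions: MnO2 (activated, 20 equiv), CH2Cl2, 20 °C, dark
Reagents that add atoms: none
Why: Chemoselective oxidation of the polyene-conjugated primary allylic alcohol by activated MnO2 should leave the saturated secondary C3 hydroxyl and the C8 ether untouched under these neutral conditions.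

Compound list
1 | 2,2-dimethylpent-4-enoic acid | C=CCC(C)(C)C(=O)O | starting material
2 | ethyllithium | [Li]CC | starting material
3 | dilithium 4,4-dimethylhept-6-ene-3,3-diolate | [Li]OC(CC)(O[Li])C(C)(C)CC=C | intermediate (not isolated)
4 | 4,4-dimethylhept-6-en-3-one | C=CCC(C)(C)C(=O)CC | intermediate
5 | potassium 4,4-dimethylhepta-2,6-dien-3-olate | C=CCC(C)(C)C(O[K])=CC | intermediate (not isolated)
6 | (±)-2-hydroxy-4,4-dimethylhept-6-en-3-one | C=CCC(C)(C)C(=O)C(C)O | intermediate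
7 | diethylphosphonoacetic acid | OC(=O)CP(=O)(OCC)OCC | starting material
8 | (±)-4,4-dimethyl-3-oxohept-6-en-2-yl (diethoxyphosphoryl)acetate | C=CCC(C)(C)C(=O)C(C)OC(=O)CP(=O)(OCC)OCC | intermediate
9 | sodium salt of the phosphonate carbanion of 8 | [Na+].C=CCC(C)(C)C(=O)C(C)OC(=O)[CH-]P(=O)(OCC)OCC | intermediate (not isolated)
10 | (±)-5-methyl-4-(2-methylpent-4-en-2-yl)furan-2(5H)-one | C=CCC(C)(C)C1=CC(=O)OC1C | intermediate
11 | 5-methyl-4-[2-methyl-1-(oxiran-2-yl)propan-2-yl]furan-2(5H)-one (all stereoisomers) | O=C1C=C(C(C)(C)CC2CO2)C(C)O1 | intermediate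
12 | 5-methyl-4-{2-methyl-1-[(2R)-oxiran-2-yl]propan-2-yl}furan-2(5H)-one (both lactone C-5 epimers) | O=C1C=C(C(C)(C)C[C@@H]2CO2)C(C)O1 | intermediate
13 | {[5-methyl-4-{2-methyl-1-[(2R)-oxiran-2-yl]propan-2-yl}furan-2-yl]oxy}tri(propan-2-yl)silane | Cc1oc(O[Si](C(C)C)(C(C)C)C(C)C)cc1C(C)(C)C[C@@H]2CO2 | intermediate (key-step precursor)
14 | (6R,7aR)-4,4,7a-trimethyl-2-oxo-2,4,5,6,7,7a-hexahydro-1-benzofuran-6-yl difluoroborinate | O=C1C=C2C(C)(C)C[C@@H](OB(F)F)C[C@@]2(C)O1 | intermediate (not isolated)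
15 | (6R,7aR)-6-hydroxy-4,4,7a-trimethyl-5,6,7,7a-tetrahydro-1-benzofuran-2(4H)-one | O=C1C=C2C(C)(C)C[C@@H](O)C[C@@]2(C)O1 | intermediate (key-step product)
16 | (6R,7aR)-2,6-bis{[bis(2-methylpropyl)alumanyl]oxy}-4,4,7a-trimethyl-2,4,5,6,7,7a-hexahydro-1-benzofuran | CC(C)C[Al](CC(C)C)OC1C=C2C(C)(C)C[C@@H](O[Al](CC(C)C)CC(C)C)C[C@@]2(C)O1 | intermediate (not isolated)
17 | (6R,7aR)-4,4,7a-trimethyl-2,4,5,6,7,7a-hexahydro-1-benzofuran-2,6-diyl diacetate (both C-2 epimers) | CC(=O)OC1C=C2C(C)(C)C[C@@H](OC(C)=O)C[C@@]2(C)O1 | intermediate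
18 | but-2-yn-1-ol | CC#CCO | starting material
19 | (but-2-yn-1-yloxy)(tert-butyl)dimethylsilane | CC#CCO[Si](C)(C)C(C)(C)C | intermediate
20 | chloro[(2E)-4-{[tert-butyl(dimethyl)silyl]oxy}but-2-en-2-yl]bis(cyclopentadienyl)zirconium | C/C(=C\CO[Si](C)(C)C(C)(C)C)[Zr](Cl)(C1C=CC=C1)C1C=CC=C1 | intermediate (not isolated)
21 | tert-butyl{[(2E)-3-iodobut-2-en-1-yl]oxy}dimethylsilane | C/C([I])=C\CO[Si](C)(C)C(C)(C)C | intermediate
22 | [(2Z)-4-{[tert-butyl(dimethyl)silyl]oxy}but-2-en-2-yl]lithium (metal trans to the CH2O group, same geometry as 21) | C/C([Li])=C\CO[Si](C)(C)C(C)(C)C | intermediate (not isolated)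
23 | bromo[(2E)-4-{[tert-butyl(dimethyl)silyl]oxy}but-2-en-2-yl]zinc | C/C([Zn]Br)=C\CO[Si](C)(C)C(C)(C)C | intermediate (not isolated)
24 | (2R,6R,7aR)-2-[(2E)-4-{[tert-butyl(dimethyl)silyl]oxy}but-2-en-2-yl]-4,4,7a-trimethyl-2,4,5,6,7,7a-hexahydro-1-benzofuran-6-yl acetate | CC(C)(C)[Si](C)(C)OC/C=C(\C)[C@H]1C=C2C(C)(C)C[C@@H](OC(C)=O)C[C@@]2(C)O1 | intermediate
25 | (2R,6R,7aR)-2-[(2E)-4-hydroxybut-2-en-2-yl]-4,4,7a-trimethyl-2,4,5,6,7,7a-hexahydro-1-benzofuran-6-yl acetate | OC/C=C(\C)[C@H]1C=C2C(C)(C)C[C@@H](OC(C)=O)C[C@@]2(C)O1 | intermediate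
26 | (2R,6R,7aR)-2-[(2E)-4-bromobut-2-en-2-yl]-4,4,7a-trimethyl-2,4,5,6,7,7a-hexahydro-1-benzofuran-6-yl acetate | BrC/C=C(\C)[C@H]1C=C2C(C)(C)C[C@@H](OC(C)=O)C[C@@]2(C)O1 | intermediate (not isolated)
27 | {(2E)-3-[(2R,6R,7aR)-6-(acetyloxy)-4,4,7a-trimethyl-2,4,5,6,7,7a-hexahydro-1-benzofuran-2-yl]but-2-en-1-yl}(triphenyl)phosphonium bromide | [Br-].c1ccccc1[P+](c1ccccc1)(c1ccccc1)C/C=C(\C)[C@H]1C=C2C(C)(C)C[C@@H](OC(C)=O)C[C@@]2(C)O1 | intermediate
28 | (2E,4E,6E)-2,7-dimethylocta-2,4,6-trienedial | O=C/C(C)=C/C=C/C=C(C)/C=O | starting material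
29 | ethyl (2E)-4-(diethoxyphosphoryl)-2-methylbut-2-enoate | CCOC(=O)/C(C)=C/CP(=O)(OCC)OCC | starting material
30 | sodium salt of the phosphonate carbanion of 29 | [Na+].CCOC(=O)/C(C)=C/[CH-]P(=O)(OCC)OCC | intermediate (not isolated)
31 | ethyl (2E,4E,6E,8E,10E)-2,6,11-trimethyl-12-oxododeca-2,4,6,8,10-pentaenoate | CCOC(=O)/C(C)=C/C=C/C(C)=C/C=C/C=C(C)/C=O | intermediate
32 | {(2E)-3-[(2R,6R,7aR)-6-(acetyloxy)-4,4,7a-trimethyl-2,4,5,6,7,7a-hexahydro-1-benzofuran-2-yl]but-2-en-1-ylidene}(triphenyl)phosphorane | c1ccccc1P(c1ccccc1)(c1ccccc1)=C/C=C(\C)[C@H]1C=C2C(C)(C)C[C@@H](OC(C)=O)C[C@@]2(C)O1 | intermediate (not isolated)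
33 | ethyl (2E,4E,6E,8E,10E,12E,14E)-15-[(2R,6R,7aR)-6-(acetyloxy)-4,4,7a-trimethyl-2,4,5,6,7,7a-hexahydro-1-benzofuran-2-yl]-2,6,11-trimethylhexadeca-2,4,6,8,10,12,14-heptaenoate | CCOC(=O)/C(C)=C/C=C/C(C)=C/C=C/C=C(C)/C=C/C=C(\C)[C@H]1C=C2C(C)(C)C[C@@H](OC(C)=O)C[C@@]2(C)O1 | intermediate
34 | (2E,4E,6E,8E,10E,12E,14E)-15-[(2R,6R,7aR)-6-hydroxy-4,4,7a-trimethyl-2,4,5,6,7,7a-hexahydro-1-benzofuran-2-yl]-2,6,11-trimethylhexadeca-2,4,6,8,10,12,14-heptaen-1-ol | OC/C(C)=C/C=C/C(C)=C/C=C/C=C(C)/C=C/C=C(\C)[C@H]1C=C2C(C)(C)C[C@@H](O)C[C@@]2(C)O1 | intermediate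
35 | (2E,4E,6E,8E,10E,12E,14E)-15-[(2R,6R,7aR)-6-hydroxy-4,4,7a-trimethyl-2,4,5,6,7,7a-hexahydro-1-benzofuran-2-yl]-2,6,11-trimethylhexadeca-2,4,6,8,10,12,14-heptaenal | C\C(C=O)=C/C=C/C(C)=C/C=C/C=C(C)/C=C/C=C(\C)[C@H]1C=C2C(C)(C)C[C@@H](O)C[C@@]2(C)O1 | target

Total step count: 18. Longest linear sequence: 15 steps (steps 1–9, 12–14 and 16–18).

Steps most likely to fail

Step 8 (attack of the furan through C7 instead of C5, hydride-shift rearrangement or fluoride opening of the activated oxirane, or loss of the silyl group before the ring closes). The fallback uses known chemistry, sets out from 12 and returns at 15. The oxirane is opened at its primary carbon with lithium iodide and AcOH in THF to the iodohydrin 4-[(4R)-4-hydroxy-5-iodo-2-methylpentan-2-yl]-5-methylfuran-2(5H)-one F1. TBSOTf (2.2 equiv) and Et3N silylate the alcohol and the lactone together to give tert-butyl({4-[(4R)-4-{[tert-butyl(dimethyl)silyl]oxy}-5-iodo-2-methylpentan-2-yl]-5-methylfuran-2-yl}oxy)dimethylsilane F2. AgOCOCF3 in CH2Cl2 (−78 → 20 °C) should then bring about the silver-assisted γ-alkylation of the silyloxyfuran by the primary iodide, a known way to alkylate 2-silyloxyfurans at the γ-carbon, through the same chair with the C3 substituent equatorial, giving (6R,7aR)-6-{[tert-butyl(dimethyl)silyl]oxy}-4,4,7a-trimethyl-5,6,7,7a-tetrahydro-1-benzofuran-2(4H)-one F3. Aqueous HF in MeCN removes the silyl ether and gives 15.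

Step 12 (poor or inverted facial selectivity at C8, because the two faces of the oxocarbenium ion differ only in methyl against methylene on C5). The fallback inverts the order of bond formation, sets out from 15 and returns at 24. Alkenyllithium 22 (2.2 equiv, Et2O, −78 °C) is added to the lactone carbonyl to give the hemiketal (6R,7aR)-2-[(2E)-4-{[tert-butyl(dimethyl)silyl]oxy}but-2-en-2-yl]-4,4,7a-trimethyl-2,4,5,6,7,7a-hexahydro-1-benzofuran-2,6-diol F4. Ionic reduction with Et3SiH and BF3·OEt2 (CH2Cl2, −78 °C) then delivers hydride instead of carbon to the C8 oxocarbenium ion, so the same intrinsic facial preference places the side chain on the opposite face and should give (2R,6R,7aR)-2-[(2E)-4-{[tert-butyl(dimethyl)silyl]oxy}but-2-en-2-yl]-4,4,7a-trimethyl-2,4,5,6,7,7a-hexahydro-1-benzofuran-6-ol F5. Ac2O, pyridine and DMAP convert it into 24.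

Step 16 (ring-opening 1,4-elimination of the ylide, whose carbanion is vinylogously β to the ring oxygen, and incomplete conversion of the 11Z isomer). The fallback reverses the polarity of the C11=C12 olefination, sets out from 25 and 31 and returns at 33. MnO2 oxidises 25 to the enal (2E)-3-[(2R,6R,7aR)-6-(acetyloxy)-4,4,7a-trimethyl-2,4,5,6,7,7a-hexahydro-1-benzofuran-2-yl]but-2-enal F6. Aldehyde 31 is reduced with NaBH4 (EtOH, 0 °C) to ethyl (2E,4E,6E,8E,10E)-12-hydroxy-2,6,11-trimethyldodeca-2,4,6,8,10-pentaenoate F7, brominated (CBr4, PPh3) to ethyl (2E,4E,6E,8E,10E)-12-bromo-2,6,11-trimethyldodeca-2,4,6,8,10-pentaenoate F8 and converted by a Michaelis–Arbuzov reaction with P(OEt)3 into ethyl (2E,4E,6E,8E,10E)-12-(diethoxyphosphoryl)-2,6,11-trimethyldodeca-2,4,6,8,10-pentaenoate F9. Deprotonation with NaN(SiMe3)2 (THF, −78 °C) gives the sodium salt of the phosphonate carbanion of F9 F10, and its Horner–Wadsworth–Emmons reaction with F6 should give 33 with an (E)-configured C11=C12 bond and no carbanion next to the ether ring.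

Further compounds
F1 | step 8 | 4-[(4R)-4-hydroxy-5-iodo-2-methylpentan-2-yl]-5-methylfuran-2(5H)-one | O=C1C=C(C(C)(C)C[C@@H](O)C[I])C(C)O1
F2 | step 8 | tert-butyl({4-[(4R)-4-{[tert-butyl(dimethyl)silyl]oxy}-5-iodo-2-methylpentan-2-yl]-5-methylfuran-2-yl}oxy)dimethylsilane | Cc1oc(O[Si](C)(C)C(C)(C)C)cc1C(C)(C)C[C@@H](O[Si](C)(C)C(C)(C)C)C[I]
F3 | step 8 | (6R,7aR)-6-{[tert-butyl(dimethyl)silyl]oxy}-4,4,7a-trimethyl-5,6,7,7a-tetrahydro-1-benzofuran-2(4H)-one | O=C1C=C2C(C)(C)C[C@@H](O[Si](C)(C)C(C)(C)C)C[C@@]2(C)O1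
F4 | step 12 | (6R,7aR)-2-[(2E)-4-{[tert-butyl(dimethyl)silyl]oxy}but-2-en-2-yl]-4,4,7a-trimethyl-2,4,5,6,7,7a-hexahydro-1-benzofuran-2,6-diol | CC(C)(C)[Si](C)(C)OC/C=C(\C)C1(O)C=C2C(C)(C)C[C@@H](O)C[C@@]2(C)O1
F5 | step 12 | (2R,6R,7aR)-2-[(2E)-4-{[tert-butyl(dimethyl)silyl]oxy}but-2-en-2-yl]-4,4,7a-trimethyl-2,4,5,6,7,7a-hexahydro-1-benzofuran-6-ol | CC(C)(C)[Si](C)(C)OC/C=C(\C)[C@H]1C=C2C(C)(C)C[C@@H](O)C[C@@]2(C)O1
F6 | step 16 | (2E)-3-[(2R,6R,7aR)-6-(acetyloxy)-4,4,7a-trimethyl-2,4,5,6,7,7a-hexahydro-1-benzofuran-2-yl]but-2-enal | O=C/C=C(\C)[C@H]1C=C2C(C)(C)C[C@@H](OC(C)=O)C[C@@]2(C)O1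
F7 | step 16 | ethyl (2E,4E,6E,8E,10E)-12-hydroxy-2,6,11-trimethyldodeca-2,4,6,8,10-pentaenoate | CCOC(=O)/C(C)=C/C=C/C(C)=C/C=C/C=C(C)/CO
F8 | step 16 | ethyl (2E,4E,6E,8E,10E)-12-bromo-2,6,11-trimethyldodeca-2,4,6,8,10-pentaenoate | CCOC(=O)/C(C)=C/C=C/C(C)=C/C=C/C=C(C)/CBr
F9 | step 16 | ethyl (2E,4E,6E,8E,10E)-12-(diethoxyphosphoryl)-2,6,11-trimethyldodeca-2,4,6,8,10-pentaenoate | CCOC(=O)/C(C)=C/C=C/C(C)=C/C=C/C=C(C)/CP(=O)(OCC)OCC
F10 | step 16 | sodium salt of the phosphonate carbanion of F9 | [Na+].CCOC(=O)/C(C)=C/C=C/C(C)=C/C=C/C=C(C)/[CH-]P(=O)(OCC)OCC
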